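**Strategy.** The target is a guai-4-en-3-one: ring A is the cyclopentenone C1–C5, ring B the seven-membered ring C1, C5–C10. Its C8 oxygen and the enone β-carbon C5 are 1,4-related across ring B, the retron of an oxa-Michael adduct, so the route passes through an 8-oxabicyclo[3.2.1]octane with an O bridge from C5 to C8. That core is made in one operation by a (5+2) cycloaddition, forming C5–C6 and C7–C8, of a 3-oxidopyrylium betaine (from Achmatowicz dearomatization of a 3-methylfuran) with methyl acrylate (C6, C7, C11). The precursor is a pyranone acetate whose side-chain stereocenter C4 steers the face; late E1cB opening of the bridge unveils the C4=C5 enone and the C8 hydroxyl.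

Key step: step 5

Remark on the chemistry: atom labels are guaiane numbers of the target (C3 carbonyl, C4 and C10 methyl-bearing, C7 bears carbinol carbon C11, C8 bears the propanoate). (S)-But-3-yn-2-ol, 3-methylfuran-2-carbaldehyde and methyl acrylate are assumed purchasable. SMILES are definitive for configuration.

Step 1
Reactants: 1 (S)-but-3-yn-2-ol
Product: 2 (S)-but-3-yn-2-yl methanesulfonate
Conditions: MsCl, Et3N, CH2Cl2, −78 to 0 °C
Reagents that add atoms: methanesulfonyl chloride, CS(=O)(=O)Cl
Why: O-sulfonylation of the propargylic alcohol does not touch the stereocenter, so the (S) configuration should be kept.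

Step 2
Reactants: 2 (S)-but-3-yn-2-yl methanesulfonate; 3 3-methylfuran-2-carbaldehyde
Product: 5 (1R,2R)-2-methyl-1-(3-methylfuran-2-yl)but-3-yn-1-ol, via allenylzinc reagent 4 (not isolated)
Conditions: Pd(OAc)2 (5 mol %), PPh3 (5 mol %), Et2Zn (3 equiv), THF, −78 to −20 °C; aq. NH4Cl
Reagents that add atoms: none
Why: Marshall propargylation: zerovalent palladium displaces the mesylate in an anti SN2' sense, transmetalation gives allenylzinc 4, and its cyclic SE2' addition to the aldehyde should set the methyl-bearing carbon (future C4) as R by net inversion with the carbinol anti to it (the carbinol center is erased later).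

Step 3
Reactants: 5 (1R,2R)-2-methyl-1-(3-methylfuran-2-yl)but-3-yn-1-ol
Product: 6 (2R)-2-[(2R)-but-3-yn-2-yl]-6-hydroxy-4-methyl-2H-pyran-3(6H)-one (anomers)
Conditions: NBS, NaHCO3, NaOAc, THF/H2O (4:1), 0 °C
Reagents that add atoms: water, O
Why: Achmatowicz oxidative ring expansion dearomatizes the furan (bromination–hydration to a cis-enedione that the carbinol oxygen recloses), the carbinol center being retained as pyranone C2 (future C5) and the propargylic center untouched.

Step 4
Reactants: 6 (2R)-2-[(2R)-but-3-yn-2-yl]-6-hydroxy-4-methyl-2H-pyran-3(6H)-one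
Product: 7 (2R)-2-[(2R)-but-3-yn-2-yl]-4-methyl-3-oxo-3,6-dihydro-2H-pyran-6-yl acetate (anomers)
Conditions: Ac2O, pyridine, DMAP (cat.), CH2Cl2, 0 °C
Reagents that add atoms: acetic anhydride, CC(=O)OC(C)=O
Why: Acetylation of the lactol hydroxyl installs the leaving group for betaine formation without affecting any center that survives.

Step 5
Reactants: 7 (2R)-2-[(2R)-but-3-yn-2-yl]-4-methyl-3-oxo-3,6-dihydro-2H-pyran-6-yl acetate; 8 methyl acrylate
Product: 10 methyl (1S,5R)-1-[(2R)-but-3-yn-2-yl]-3-methyl-2-oxo-8-oxabicyclo[3.2.1]oct-3-ene-6-carboxylate (both C6 epimers of the bicycle, i.e. both C7 epimers in target numbering), via 3-oxidopyrylium betaine 9 (not isolated)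
Conditions: i-Pr2NEt (1.5 equiv), 8 (15 equiv), MeCN, 25 to 50 °C, slow addition of 7
Reagents that add atoms: none
Why: Amine-induced loss of acetate from 7 gives the planar 3-oxidopyrylium betaine 9, a carbonyl-ylide-type dipole whose termini C5 and C8 add suprafacially across C6=C7 of the acrylate in a concerted but asynchronous six-electron (5+2) cycloaddition. The closest known reaction type is the intermolecular oxidopyrylium–alkene cycloaddition of pyranone acetates with acrylates. It closes ring B (C1–C5–C6–C7–C8–C9–C10) and the oxolane C5–C6–C7–C8–O at once, by intermolecular cycloaddition with both bonds formed on one face of the betaine. C5 and C8 become stereocenters, mutually cis by the bridge, and their absolute sense is controlled by C4: in the reactive rotamer the C4 hydrogen lies in the ring plane next to the oxido oxygen (allylic 1,3-strain), the methyl group stands anti to the forming C5–C6 bond and the slim ethynyl group flanks the incoming alkene, so the (R) center should direct addition to the face that gives the (1S,5R) bicycle; the minor facial isomer is a diastereomer and is removed by chromatography. Regioselectivity is needed and is secured twice: the oxido-flanked, nucleophilic and substituted terminus C5 bonds to the unsubstituted acrylate β-carbon, the oxocarbenium-like terminus C8 to the ester-bearing carbon. The C7 configuration (ester exo or endo) is not needed from this step because step 6 sets it under thermodynamic control, and excess acrylate keeps trapping ahead of betaine dimerization.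

Step 6
Reactants: 10 methyl (1S,5R)-1-[(2R)-but-3-yn-2-yl]-3-methyl-2-oxo-8-oxabicyclo[3.2.1]oct-3-ene-6-carboxylate
Product: 12 methyl (1S,3S,5R,6S)-1-[(2R)-but-3-yn-2-yl]-3-methyl-2-oxo-8-oxabicyclo[3.2.1]octane-6-carboxylate, via lithium enolate 11 (not isolated)
Conditions: LiBH(s-Bu)3 (1.05 equiv), THF, −78 °C; MeOH; then NaOMe (0.3 equiv), MeOH, 0 °C to rt
Reagents that add atoms: none
Why: Conjugate (1,4) reduction of the enone by the bulky borohydride gives enolate 11, and after protonation methoxide equilibrates both epimerizable centers to the thermodynamic isomer, with the C10 methyl equatorial on the chair oxanone and the C7 ester exo (syn to the oxygen bridge, clear of the axial C10–H), which are the C10 and C7 configurations of the target.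

Step 7
Reactants: 12 methyl (1S,3S,5R,6S)-1-[(2R)-but-3-yn-2-yl]-3-methyl-2-oxo-8-oxabicyclo[3.2.1]octane-6-carboxylate
Product: 15 (1S,3S,5R,6S)-1-[(2R)-but-3-yn-2-yl]-6-(2-hydroxypropan-2-yl)-3-methyl-8-oxabicyclo[3.2.1]octan-2-one, via silyl enol ether ester 13 (not isolated), via silyl enol ether carbinol 14 (not isolated)
Conditions: TESOTf, Et3N, CH2Cl2, 0 °C; then MeMgBr/CeCl3 (6 equiv), THF, −78 to 0 °C; then 1 M HCl, THF, 0 °C; K2CO3, MeOH, rt
Reagents that add atoms: methylmagnesium bromide, C[Mg]Br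
Why: Soft enolization masks the only ketone as silyl enol ether 13 so that the weakly basic organocerium reagent adds twice to the ester (Grignard-type double addition) to give the tertiary carbinol, after which acid unmasks the ketone and carbonate returns C10 to the equatorial methyl epimer.

Step 8
Reactants: 15 (1S,3S,5R,6S)-1-[(2R)-but-3-yn-2-yl]-6-(2-hydroxypropan-2-yl)-3-methyl-8-oxabicyclo[3.2.1]octan-2-one
Product: 16 (1S,3S,5R,6S)-6-(2-hydroxypropan-2-yl)-3-methyl-1-[(2S)-3-oxobutan-2-yl]-8-oxabicyclo[3.2.1]octan-2-one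
Conditions: Ph3PAuNTf2 (2 mol %), MeOH/H2O (10:1), 50 °C
Reagents that add atoms: water, O
Why: Gold-catalysed Markovnikov hydration of the terminal alkyne should give the methyl ketone (C3 carbonyl, C2 methyl) under near-neutral conditions that spare the tertiary alcohol, the ether bridge and the C4 center.

Step 9
Reactants: 16 (1S,3S,5R,6S)-6-(2-hydroxypropan-2-yl)-3-methyl-1-[(2S)-3-oxobutan-2-yl]-8-oxabicyclo[3.2.1]octan-2-one
Product: 18 (4S,5S,7S,8R,10S)-5,8-epoxy-11-hydroxyguai-1-en-3-one, via aldol adduct 17 (not isolated)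
Conditions: pyrrolidine (0.5 equiv), AcOH (0.5 equiv), toluene, 80 °C
Reagents that add atoms: none
Why: Intramolecular aldol condensation under enamine catalysis closes ring A (5-exo-trig attack of C2 on the C1 ketone, then dehydration), the amine forming the less substituted enamine at the methyl group and not at the hindered C4–H, whose enolization would expel the bridge oxygen too early, while C10 stays equatorial.

Step 10
Reactants: 18 (4S,5S,7S,8R,10S)-5,8-epoxy-11-hydroxyguai-1-en-3-one
Product: 19 (1R,4S,5R,7S,8R,10S)-5,8-epoxy-11-hydroxyguaian-3-one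
Conditions: H2 (1 atm), 10% Pd/C, EtOAc, rt
Reagents that add atoms: none
Why: Heterogeneous hydrogenation should deliver hydrogen to C1 from the exo face (the side of the oxygen bridge, away from the two-carbon bridge), placing H1 cis to the bridge oxygen as in the target.

Step 11
Reactants: 19 (1R,4S,5R,7S,8R,10S)-5,8-epoxy-11-hydroxyguaian-3-one
Product: 21 (1R,7S,8R,10S)-11-hydroxy-3-oxoguai-4-en-8-yl propanoate, via diol enone 20 (not isolated)
Conditions: DBU (2 equiv), CH2Cl2, 0 °C to rt; then (EtCO)2O (1.3 equiv), DMAP (cat.), 0 °C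
Reagents that add atoms: propanoic anhydride, CCC(=O)OC(=O)CC
Why: E1cB β-elimination from the C3 enolate (toward C4) expels the bridge oxygen from C5 with strain release to give the tetrasubstituted C4=C5 enone and the C8 hydroxyl with its configuration intact, and DMAP-catalysed acylation then esterifies this secondary alcohol in preference to the tertiary C11 hydroxyl.

Step 12
Reactants: 21 (1R,7S,8R,10S)-11-hydroxy-3-oxoguai-4-en-8-yl propanoate
Product: 22 (1R,7S,8R,10S)-11-acetoxy-3-oxoguai-4-en-8-yl propanoate (target)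
Conditions: Ac2O (3 equiv), Sc(OTf)3 (5 mol %), MeCN, −20 °C
Reagents that add atoms: acetic anhydride, CC(=O)OC(C)=O
Why: Lewis-acid-catalysed acetylation at low temperature should esterify the hindered tertiary alcohol without elimination and without touching any stereocenter.

**Compound list**

1 | (S)-but-3-yn-2-ol | C#C[C@H](C)O | starting material
2 | (S)-but-3-yn-2-yl methanesulfonate | C#C[C@H](C)OS(C)(=O)=O | intermediate
3 | 3-methylfuran-2-carbaldehyde | Cc1ccoc1C=O | starting material
4 | (aR)-buta-1,2-dien-1-yl(ethyl)zinc (not isolated) | [H]C([Zn]CC)=[C@@]=C([H])C | intermediate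
5 | (1R,2R)-2-methyl-1-(3-methylfuran-2-yl)but-3-yn-1-ol | C#C[C@@H](C)[C@@H](O)c1occc1C | intermediate
6 | (2R)-2-[(2R)-but-3-yn-2-yl]-6-hydroxy-4-methyl-2H-pyran-3(6H)-one (anomers) | C#C[C@@H](C)[C@H]1OC(O)C=C(C)C1=O | intermediate
7 | (2R)-2-[(2R)-but-3-yn-2-yl]-4-methyl-3-oxo-3,6-dihydro-2H-pyran-6-yl acetate (anomers) | C#C[C@@H](C)[C@H]1OC(OC(C)=O)C=C(C)C1=O | intermediate
8 | methyl acrylate | C=CC(=O)OC | starting material
9 | 2-[(2R)-but-3-yn-2-yl]-4-methylpyrylium-3-olate (not isolated) | C#C[C@@H](C)c1[o+]ccc(C)c1[O-] | intermediate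
10 | methyl (1S,5R)-1-[(2R)-but-3-yn-2-yl]-3-methyl-2-oxo-8-oxabicyclo[3.2.1]oct-3-ene-6-carboxylate (both C6 epimers) | O1[C@@H]2C=C(C)C(=O)[C@]1(CC2C(=O)OC)[C@H](C)C#C | intermediate
11 | lithium (1S,5R)-1-[(2R)-but-3-yn-2-yl]-6-(methoxycarbonyl)-3-methyl-8-oxabicyclo[3.2.1]oct-2-en-2-olate (both C6 epimers; not isolated) | O1[C@@H]2CC(C)=C([O-])[C@]1(CC2C(=O)OC)[C@H](C)C#C.[Li+] | intermediate
12 | methyl (1S,3S,5R,6S)-1-[(2R)-but-3-yn-2-yl]-3-methyl-2-oxo-8-oxabicyclo[3.2.1]octane-6-carboxylate (ester exo, methyl equatorial) | O1[C@@H]2C[C@H](C)C(=O)[C@]1(C[C@@H]2C(=O)OC)[C@H](C)C#C | intermediate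
13 | methyl (1S,5R,6S)-1-[(2R)-but-3-yn-2-yl]-3-methyl-2-(triethylsilyloxy)-8-oxabicyclo[3.2.1]oct-2-ene-6-carboxylate (not isolated) | O1[C@@H]2CC(C)=C(O[Si](CC)(CC)CC)[C@]1(C[C@@H]2C(=O)OC)[C@H](C)C#C | intermediate
14 | 2-[(1S,5R,6S)-1-[(2R)-but-3-yn-2-yl]-3-methyl-2-(triethylsilyloxy)-8-oxabicyclo[3.2.1]oct-2-en-6-yl]propan-2-ol (not isolated) | O1[C@@H]2CC(C)=C(O[Si](CC)(CC)CC)[C@]1(C[C@@H]2C(C)(C)O)[C@H](C)C#C | intermediate
15 | (1S,3S,5R,6S)-1-[(2R)-but-3-yn-2-yl]-6-(2-hydroxypropan-2-yl)-3-methyl-8-oxabicyclo[3.2.1]octan-2-one | O1[C@@H]2C[C@H](C)C(=O)[C@]1(C[C@@H]2C(C)(C)O)[C@H](C)C#C | intermediate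
16 | (1S,3S,5R,6S)-6-(2-hydroxypropan-2-yl)-3-methyl-1-[(2S)-3-oxobutan-2-yl]-8-oxabicyclo[3.2.1]octan-2-one | O1[C@@H]2C[C@H](C)C(=O)[C@]1(C[C@@H]2C(C)(C)O)[C@H](C)C(C)=O | intermediate
17 | (4S,5S,7S,8R,10S)-5,8-epoxy-1,11-dihydroxyguaian-3-one (C1 carbinol configuration left open, lost on dehydration; not isolated) | O1[C@@H]2C[C@H](C)C3(O)CC(=O)[C@@H](C)[C@@]31C[C@@H]2C(C)(C)O | intermediate
18 | (4S,5S,7S,8R,10S)-5,8-epoxy-11-hydroxyguai-1-en-3-one | O1[C@@H]2C[C@H](C)C3=CC(=O)[C@@H](C)[C@@]31C[C@@H]2C(C)(C)O | intermediate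
19 | (1R,4S,5R,7S,8R,10S)-5,8-epoxy-11-hydroxyguaian-3-one | O1[C@@H]2C[C@H](C)[C@H]3CC(=O)[C@@H](C)[C@@]31C[C@@H]2C(C)(C)O | intermediate
20 | (1R,7S,8R,10S)-8,11-dihydroxyguai-4-en-3-one (not isolated) | O[C@@H]1C[C@H](C)[C@H]2CC(=O)C(C)=C2C[C@@H]1C(C)(C)O | intermediate
21 | (1R,7S,8R,10S)-11-hydroxy-3-oxoguai-4-en-8-yl propanoate | CCC(=O)O[C@@H]1C[C@H](C)[C@H]2CC(=O)C(C)=C2C[C@@H]1C(C)(C)O | intermediate
22 | (1R,7S,8R,10S)-11-acetoxy-3-oxoguai-4-en-8-yl propanoate (CNP0288556.1) | CCC(=O)O[C@@H]1C[C@H](C)[C@H]2CC(=O)C(C)=C2C[C@@H]1C(C)(C)OC(C)=O | target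

**Step count.** Total steps: 12. Longest linear sequence: 12 steps (from 1 to 22); 3 and 8 enter directly.

**Steps most likely to fail**

Step 5. The process at risk is facial discrimination: methyl and ethynyl on C4 may not differentiate the two faces of the betaine enough, and the betaine may dimerize before it is trapped. The fallback adds reagent control to substrate control. Setting out from 7, the betaine is trapped with the acrylate of methyl (S)-lactate, (2S)-1-methoxy-1-oxopropan-2-yl prop-2-enoate F1 (from methyl (S)-lactate and acryloyl chloride). This gives the lactate cycloadduct F2, whose facial diastereomers are separated. Conjugate reduction with LiBH(s-Bu)3 gives the saturated keto lactate F3, and NaOMe/MeOH both equilibrates C7/C10 and exchanges the lactate for the methyl ester. The sequence comes back to the route at 12.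

Step 6. The process at risk is ring opening: under methoxide the C7 ester enolate may expel the bridge oxygen from C8 (β-elimination) faster than it is reprotonated to the exo epimer. The fallback replaces the ester by a more acidic acyl group that an amine base can equilibrate. Setting out from 7, cycloaddition with S-ethyl prop-2-enethioate F4 (from acryloyl chloride and ethanethiol) gives the thioester cycloadduct F5. LiBH(s-Bu)3 reduction followed by DBU in CH2Cl2 gives the exo keto thioester F6. TESOTf/Et3N gives its silyl enol ether F7, and MeMgBr/CeCl3 converts the thioester into carbinol 14. Acid work-up comes back to the route at 15.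

Step 9. The process at risk is enolization of the C3 ketone toward C4 with early expulsion of the bridge oxygen, which would leave a C1 carbinol that cannot dehydrate. The fallback makes C2 the only nucleophilic site by phosphonate activation. Setting out from 15, aerobic coupling with diethyl phosphite catalysed by copper iodide (CuI) gives the alkynylphosphonate F8. Gold-catalysed hydration (Ph3PAuNTf2) gives the β-ketophosphonate F9. Intramolecular Horner–Wadsworth–Emmons olefination with the C1 ketone (LiCl, DBU, MeCN) comes back to the route at 18, bypassing 16 and 17.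

**Further compounds**

F1 | step 5 | (2S)-1-methoxy-1-oxopropan-2-yl prop-2-enoate | C=CC(=O)O[C@@H](C)C(=O)OC
F2 | step 5 | (2S)-1-methoxy-1-oxopropan-2-yl (1S,5R)-1-[(2R)-but-3-yn-2-yl]-3-methyl-2-oxo-8-oxabicyclo[3.2.1]oct-3-ene-6-carboxylate (both C6 epimers) | O1[C@@H]2C=C(C)C(=O)[C@]1(CC2C(=O)O[C@@H](C)C(=O)OC)[C@H](C)C#C
F3 | step 5 | (2S)-1-methoxy-1-oxopropan-2-yl (1S,5R)-1-[(2R)-but-3-yn-2-yl]-3-methyl-2-oxo-8-oxabicyclo[3.2.1]octane-6-carboxylate (C3 and C6 epimers) | O1[C@@H]2CC(C)C(=O)[C@]1(CC2C(=O)O[C@@H](C)C(=O)OC)[C@H](C)C#C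
F4 | step 6 | S-ethyl prop-2-enethioate | C=CC(=O)SCC
F5 | step 6 | S-ethyl (1S,5R)-1-[(2R)-but-3-yn-2-yl]-3-methyl-2-oxo-8-oxabicyclo[3.2.1]oct-3-ene-6-carbothioate (both C6 epimers) | O1[C@@H]2C=C(C)C(=O)[C@]1(CC2C(=O)SCC)[C@H](C)C#C
F6 | step 6 | S-ethyl (1S,3S,5R,6S)-1-[(2R)-but-3-yn-2-yl]-3-methyl-2-oxo-8-oxabicyclo[3.2.1]octane-6-carbothioate | O1[C@@H]2C[C@H](C)C(=O)[C@]1(C[C@@H]2C(=O)SCC)[C@H](C)C#C
F7 | step 6 | S-ethyl (1S,5R,6S)-1-[(2R)-but-3-yn-2-yl]-3-methyl-2-(triethylsilyloxy)-8-oxabicyclo[3.2.1]oct-2-ene-6-carbothioate | O1[C@@H]2CC(C)=C(O[Si](CC)(CC)CC)[C@]1(C[C@@H]2C(=O)SCC)[C@H](C)C#C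
F8 | step 9 | diethyl {(3R)-3-[(1S,3S,5R,6S)-6-(2-hydroxypropan-2-yl)-3-methyl-2-oxo-8-oxabicyclo[3.2.1]octan-1-yl]but-1-yn-1-yl}phosphonate | O1[C@@H]2C[C@H](C)C(=O)[C@]1(C[C@@H]2C(C)(C)O)[C@H](C)C#CP(=O)(OCC)OCC
F9 | step 9 | diethyl {(3S)-3-[(1S,3S,5R,6S)-6-(2-hydroxypropan-2-yl)-3-methyl-2-oxo-8-oxabicyclo[3.2.1]octan-1-yl]-2-oxobutyl}phosphonate | O1[C@@H]2C[C@H](C)C(=O)[C@]1(C[C@@H]2C(C)(C)O)[C@H](C)C(=O)CP(=O)(OCC)OCC
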